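## Retrosynthetic overview

1. The target is cut at the C5–C6 sp3–sp2 bond of the side chain (B-alkyl Suzuki–Miyaura coupling), giving a coumarin dienyl ether (hydroborated in situ) and an (E)-iodoalkene that already carries the 9R,10R,11-triol.
2. The iodo-triol comes from an (E,E)-iodo-dienol by asymmetric anti-dihydroxylation: ketone-catalysed epoxidation, then water opening of the oxirane with inversion at the carbon remote from the carbinol.
3. The iodo-dienol comes from cross-metathesis of (E)-1-iodo-2-methylpenta-1,4-diene with 2-methylbut-3-en-2-ol; the iodo-diene comes from carboalumination/iodination of pent-1-en-4-yne.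
4. The dienyl ether comes from semi-reduction of an enyne ether, made by O7-selective Mitsunobu coupling of 5,7-dihydroxycoumarin with (E)-3-methylpent-2-en-4-yn-1-ol.
5. Rings: none is built. The coumarin bicycle is bought intact; the only ring formed is the transient oxirane, opened in the same flask.

Assumption: the target is the (2E,6E,9R,10R) isomer exactly as the SMILES is written; the chiral ketone of step 3 is a catalyst (prepared from L-sorbose), not a starting material.

## Route

Step 1
Reactants: 1 pent-1-en-4-yne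
Product: 3 (1E)-1-iodo-2-methylpenta-1,4-diene, via alkenylalane 2 (not isolated)
Conditions: AlMe3 (2.0 equiv), Cp2ZrCl2 (0.25 equiv), CH2Cl2, 0 °C to rt; then I2 (1.2 equiv), THF, −30 to 0 °C
Reagents that add atoms: trimethylaluminium, C[Al](C)C; iodine, II
Why: Negishi zirconium-catalysed carboalumination adds Me and Al syn across the terminal alkyne with Al on the terminal carbon, and iodinolysis of the C–Al bond proceeds with retention, so the E iodoalkene forms and the isolated vinyl group is untouched.

Step 2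
Reactants: 3 (1E)-1-iodo-2-methylpenta-1,4-diene; 4 2-methylbut-3-en-2-ol (4 equiv)
Product: 5 (3E,6E)-7-iodo-2,6-dimethylhepta-3,6-dien-2-ol
Conditions: second-generation Grubbs catalyst RuCl2(=CHPh)(PCy3)(H2IMes) (3 mol %), 1,4-benzoquinone (10 mol %), CH2Cl2, 40 °C
Reagents that add atoms: none
Why: Olefin cross-metathesis engages only the monosubstituted alkene of 3 (the trisubstituted iodoalkene is too hindered and electron-poor), the bulky tertiary carbinol partner homodimerises slowly and enforces E geometry, and benzoquinone suppresses Ru–H migration of the skipped diene.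

Step 3
Reactants: 5 (3E,6E)-7-iodo-2,6-dimethylhepta-3,6-dien-2-ol
Product: 7 (3R,4R,6E)-7-iodo-2,6-dimethylhept-6-ene-2,3,4-triol, via epoxy alcohol 6 (not isolated)
Conditions: ent-Shi ketone (1,2:4,5-di-O-isopropylidene-β-L-erythro-hexo-2,3-diulo-2,6-pyranose, 30 mol %), Oxone (2KHSO5·KHSO4·K2SO4; 1.4 equiv KHSO5), K2CO3, Bu4NHSO4 (4 mol %), MeCN/DME–aq. Na2B4O7/Na2H2(edta) buffer, pH 10.5, 0 °C, 3 h; then, once the oxidant is spent, 1 M H2SO4 to pH 1, 40 °C, 6 h
Reagents that add atoms: potassium peroxymonosulfate (active part of Oxone), [K+].[O-]S(=O)(=O)OO; water, O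
Why: Proposed new method: a one-flask ketone-catalysed asymmetric anti-dihydroxylation of an (E)-allylic tertiary alcohol that also carries an iodoalkene. The dioxirane of the ent-Shi ketone transfers oxygen through the spiro transition state to one face of the trans-disubstituted alkene (the iodoalkene is too electron-poor to compete) and sets both stereocentres as the (2R,3S)-oxirane 6. After the pH switch, water opens the protonated oxirane by an A-2 (SN2-like) attack with inversion only at the carbon remote from the carbinol, because the other carbon is neopentyl-like and inductively deactivated by the adjacent C–OH, which gives the 3R,4R anti-triol. Closest known reactions: Shi epoxidation of trans-hydroxyalkenes and the separate acid-catalysed C3-selective hydrolysis of 2,3-epoxy alcohols.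

Step 4
Reactants: 8 5,7-dihydroxy-2H-chromen-2-one; 9 (2E)-3-methylpent-2-en-4-yn-1-ol
Product: 10 5-hydroxy-7-{[(2E)-3-methylpent-2-en-4-yn-1-yl]oxy}-2H-chromen-2-one
Conditions: PPh3 (1.05 equiv), DIAD (1.05 equiv), THF, 0 °C to rt
Reagents that add atoms: none
Why: Mitsunobu etherification: the betaine deprotonates the more acidic, unhindered 7-OH (the 5-OH is peri-shielded by H-4), and SN2 displacement at the primary allylic carbon keeps the E geometry.

Step 5
Reactants: 10 5-hydroxy-7-{[(2E)-3-methylpent-2-en-4-yn-1-yl]oxy}-2H-chromen-2-one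
Product: 11 5-hydroxy-7-{[(2E)-3-methylpenta-2,4-dien-1-yl]oxy}-2H-chromen-2-one
Conditions: Zn dust activated with Cu(OAc)2 and AgNO3, MeOH/THF/H2O, 40 °C
Reagents that add atoms: none
Why: Boland-type semi-reduction with activated zinc delivers two hydrogens only to a conjugated alkyne, converting the terminal enyne into a vinyl group without touching the trisubstituted alkene, the lactone or the aryl allyl ether.

Step 6
Reactants: 11 5-hydroxy-7-{[(2E)-3-methylpenta-2,4-dien-1-yl]oxy}-2H-chromen-2-one; 7 (3R,4R,6E)-7-iodo-2,6-dimethylhept-6-ene-2,3,4-triol (0.9 equiv)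
Product: 13 5-hydroxy-7-{[(2E,6E,9R,10R)-9,10,11-trihydroxy-3,7,11-trimethyldodeca-2,6-dien-1-yl]oxy}-2H-chromen-2-one, via alkylborane 12 (not isolated)
Conditions: 9-BBN-H (2.2 equiv), THF, 0 °C to rt; then 7, PdCl2(dppf) (5 mol %), AsPh3 (10 mol %), 3 M aq. K3PO4, DMF, rt; aq. NH4Cl work-up
Reagents that add atoms: none
Why: 9-BBN-H adds anti-Markovnikov to the only monosubstituted alkene (the phenol is masked in situ as its borinate), and the B-alkyl Suzuki–Miyaura coupling joins C5 to the iodoalkene carbon with retention of E geometry under mild aqueous base that tolerates the free triol, with no stereocentre touched.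

## Compound list

1 | pent-1-en-4-yne | C#CCC=C | starting material
2 | dimethyl[(1E)-2-methylpenta-1,4-dien-1-yl]alumane | C=CC/C(C)=C/[Al](C)C | intermediate
3 | (1E)-1-iodo-2-methylpenta-1,4-diene | C=CC/C(C)=C/I | intermediate
4 | 2-methylbut-3-en-2-ol | C=CC(C)(C)O | starting material
5 | (3E,6E)-7-iodo-2,6-dimethylhepta-3,6-dien-2-ol | CC(C)(O)/C=C/C/C(C)=C/I | intermediate
6 | 2-[(2R,3S)-3-[(2E)-3-iodo-2-methylprop-2-en-1-yl]oxiran-2-yl]propan-2-ol | I/C=C(\C)C[C@@H]1O[C@H]1C(C)(C)O | intermediate
7 | (3R,4R,6E)-7-iodo-2,6-dimethylhept-6-ene-2,3,4-triol | I/C=C(\C)C[C@@H](O)[C@@H](O)C(C)(C)O | intermediate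
8 | 5,7-dihydroxy-2H-chromen-2-one (5,7-dihydroxycoumarin) | Oc1cc(O)c2ccc(=O)oc2c1 | starting material
9 | (2E)-3-methylpent-2-en-4-yn-1-ol | C#C/C(C)=C/CO | starting material
10 | 5-hydroxy-7-{[(2E)-3-methylpent-2-en-4-yn-1-yl]oxy}-2H-chromen-2-one | C#C/C(C)=C/COc1cc(O)c2ccc(=O)oc2c1 | intermediate
11 | 5-hydroxy-7-{[(2E)-3-methylpenta-2,4-dien-1-yl]oxy}-2H-chromen-2-one | C=C/C(C)=C/COc1cc(O)c2ccc(=O)oc2c1 | intermediate
12 | 5-[(9-borabicyclo[3.3.1]nonan-9-yl)oxy]-7-{[(2E)-5-(9-borabicyclo[3.3.1]nonan-9-yl)-3-methylpent-2-en-1-yl]oxy}-2H-chromen-2-one | C/C(=C\COc1cc(OB2C3CCCC2CCC3)c2ccc(=O)oc2c1)CCB1C2CCCC1CCC2 | intermediate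
13 | 5-hydroxy-7-{[(2E,6E,9R,10R)-9,10,11-trihydroxy-3,7,11-trimethyldodeca-2,6-dien-1-yl]oxy}-2H-chromen-2-one | C/C(=C\COc1cc(O)c2ccc(=O)oc2c1)CC/C=C(\C)C[C@@H](O)[C@@H](O)C(C)(C)O | target

## Step count and risk

Total steps: 6. Longest linear sequence: 4 (steps 1, 2, 3, 6).

Steps most likely to fail:

**Step 3 (the proposed new step).**
- The dioxirane may oxidise the iodoalkene.
- Base-induced Payne migration of 6 before the pH switch, or any water attack at the carbinol-side oxirane carbon, gives the enantiomeric triol and erodes ee.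
- The D-fructose-derived ketone would give the wrong enantiomer, so the L-sorbose-derived catalyst is required.

Fallback (known chemistry only), setting out from 3 and coming back at 7: Lemieux–Johnson cleavage of the monosubstituted alkene of 3 (OsO4 cat., NaIO4, 2,6-lutidine, dioxane/H2O) gives (3E)-4-iodo-3-methylbut-3-enal F1, used crude. The D-proline-catalysed direct aldol of F1 with 1-hydroxypropan-2-one (DMSO, rt; enamine aldol through the Houk–List transition state, anti-diol) gives (3R,4R,6E)-3,4-dihydroxy-7-iodo-6-methylhept-6-en-2-one F2 after chromatographic removal of the minor syn isomer. MeMgBr (4 equiv, THF, −78 °C) adds to the methyl ketone of F2 and gives 7. This bypasses steps 2 and 3.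

**Step 4.**
- Competing O5- or bis-alkylation of the dihydroxycoumarin.

Fallback, setting out from 8 and coming back at 10: Ac2O/pyridine gives 2-oxo-2H-chromene-5,7-diyl diacetate F3. PhSH/imidazole in NMP removes the acetate of the more acidic 7-phenol and gives 7-hydroxy-2-oxo-2H-chromen-5-yl acetate F4. Mitsunobu coupling of F4 with 9 (PPh3, DIAD, THF) gives 7-{[(2E)-3-methylpent-2-en-4-yn-1-yl]oxy}-2-oxo-2H-chromen-5-yl acetate F5. K2CO3/MeOH removes the 5-acetate and gives 10.

**Step 6.**
- The free triol and phenoxide may slow transmetalation.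
- Zerovalent palladium may ionise the aryl allyl ether.

Fallback, setting out from 7 and coming back at 13: TESOTf/2,6-lutidine (CH2Cl2, −78 °C to 0 °C) converts 7 into the lipophilic (3R,4R,6E)-7-iodo-2,6-dimethyl-2,3,4-tris[(triethylsilyl)oxy]hept-6-ene F6. F6 is coupled with borane 12 under the step 6 conditions (shorter reaction time, lower catalyst loading) to give 5-hydroxy-7-{[(2E,6E,9R,10R)-3,7,11-trimethyl-9,10,11-tris[(triethylsilyl)oxy]dodeca-2,6-dien-1-yl]oxy}-2H-chromen-2-one F7. HF·pyridine (THF, 0 °C) removes the three silyl groups and gives 13.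

## Further compounds

F1 | step 3 | (3E)-4-iodo-3-methylbut-3-enal | O=CC/C(C)=C/I
F2 | step 3 | (3R,4R,6E)-3,4-dihydroxy-7-iodo-6-methylhept-6-en-2-one | I/C=C(\C)C[C@@H](O)[C@@H](O)C(C)=O
F3 | step 4 | 2-oxo-2H-chromene-5,7-diyl diacetate | CC(=O)Oc1cc(OC(C)=O)c2ccc(=O)oc2c1
F4 | step 4 | 7-hydroxy-2-oxo-2H-chromen-5-yl acetate | Oc1cc(OC(C)=O)c2ccc(=O)oc2c1
F5 | step 4 | 7-{[(2E)-3-methylpent-2-en-4-yn-1-yl]oxy}-2-oxo-2H-chromen-5-yl acetate | C#C/C(C)=C/COc1cc(OC(C)=O)c2ccc(=O)oc2c1
F6 | step 6 | (3R,4R,6E)-7-iodo-2,6-dimethyl-2,3,4-tris[(triethylsilyl)oxy]hept-6-ene | I/C=C(\C)C[C@@H](O[Si](CC)(CC)CC)[C@@H](O[Si](CC)(CC)CC)C(C)(C)O[Si](CC)(CC)CC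
F7 | step 6 | 5-hydroxy-7-{[(2E,6E,9R,10R)-3,7,11-trimethyl-9,10,11-tris[(triethylsilyl)oxy]dodeca-2,6-dien-1-yl]oxy}-2H-chromen-2-one | C/C(=C\COc1cc(O)c2ccc(=O)oc2c1)CC/C=C(\C)C[C@@H](O[Si](CC)(CC)CC)[C@@H](O[Si](CC)(CC)CC)C(C)(C)O[Si](CC)(CC)CC
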